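At early times, before J has piled up, ask how many turnovers of G into J each charged Q has made per minute: the earlier grey run gives 0.750 min⁻¹ by 10.0 min, and the earlier teal run gives 1.33 min⁻¹ by 6.00 min, twice as many.

| setting | grey | teal | birch | ash | oak | elm |
|---|---|---|---|---|---|---|
| G | 0.13 M | 0.40 M | 0.20 M | 0.20 M | 0.20 M | 0.20 M |
| Q | 2 mol% | 2 mol% | 2 mol% | 2 mol% | 2 mol% | 2 mol% |
| Z | 1.6 mM | 1.6 mM | 3.0 mM | 1.6 mM | 0.80 mM | 5.0 mM |
| remark | run made earlier | run made earlier |  |  |  |  |
| time |  |  | 2.0 h | 2.0 h | 2.0 h | 2.0 h |

- grey (time / min: J / %, G / %): 2.00: 1, 95; 4.00: 7, 93; 10.0: 15, 85; 25.0: 29, 73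
- teal (time / min: J / %, G / %): 6.00: 16, 82; 12.0: 28, 68; 20.0: 46, 52; 25.0: 55, 42

(standard deviation of a reading: 2 percentage points)

* all flasks from highest to lowest amount of J, in percent of the G charged, at 2.0 h (birch / ash / oak / elm)
* the amount of J, in percent of the G charged of the flask you put first, at 2.0 h
* the amount of J, in percent of the G charged of the flask you put last, at 2.0 h

- amounts and yields of J count X too
- what was read earlier has a scatter of 2 percentage points, one standard deviation
- candidate steps: G + Q -> E; E -> Q + J; Q + Z -> L; Q + J <-> X

Read the table column against column. Elm has 1.25 as its dose, the Z charged as a fraction of the Q charged, and the same fraction reads 0.615 for grey and 0.200 for teal. If each Z takes one Q, the share left working is one minus the dose, and dividing by it brings grey to 1.95 min⁻¹ and teal to 1.67 min⁻¹ per working Q, a gap that a scatter of 2 percentage points on readings near 15 % covers.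

Along the same columns, the dose is 0.200 for oak, 0.400 for ash and 0.750 for birch, so I would put J in that order, with elm last. Elm's dose is above one, which makes Q the limiting reagent of the capture by Z. I give no number for elm: the dose tells where its catalyst ends, not how much J Q makes on the way there.

The forecast, holding that “Z removes Q one-for-one and irreversibly”, gives oak > ash > birch > elm, with oak at 98 % (range 92 % to 100 %) and elm at 0 % (range 0 % to 2 %).

The flasks give oak > ash > birch > elm, with oak at 99.1 % and elm at 20.3 %.

    G + Q → E (k = 1200 M⁻¹ h⁻¹)
    E → Q + J (k = 110 h⁻¹)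
    Q + Z → L (k = 8500 M⁻¹ h⁻¹)
    Q + J ⇌ X (K = 2.10 M⁻¹, k = 3.30 M⁻¹ h⁻¹)

Elm's shortfall comes mainly from the path from Q + Z to L: without that path, elm reaches 99.8 %. Yet at the start of elm Q is used by G 5.6 times as fast as by Z, and J appears before the capture ends. By 2.00 h, L holds 99.9 % of elm's catalyst, and the Z left, 20.1 % of its charge, matches one minus the inverse dose, 20.0 %. The neighbour flask that is elm with 3.4 mol% of Q has a dose of 0.735; in that neighbour L holds 73.5 % of the catalyst, Z stands at 0 %, and J reaches 91.4 %.

The runs were computed for substances that don't exist; noise was put on by code.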